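**Plan** (chromene numbering of the target: O1, C2, C3, C4, C4a, C5–C8, C8a)

1. Retrosynthesis: the C7 phenol is unmasked last from a MOM ether; the pyran ring is then cut at C4–C4a and O1–C8a (O1–C2 forms in the same event), which leads back to a C4a≡C8a aryne of the fully substituted benzo ring and 3-methylbut-2-enal (prenal).
2. Enabling feature: the methoxy group on C5, next to C4a, polarises the aryne so that the aldehyde oxygen bonds to C8a and the formyl carbon to C4a; the O1–C2(CH3)2–C3=C4 unit of the pyran ring is prenal, delivered by [2+2] addition, benzoxete opening and oxa-6π closure.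
3. The aryne is stored as an ortho-silylaryl triflate (TMS on C8a, OTf on C4a; both helpers leave in the key step); the 1,2-diketone on C6 is cut at both aryl–CO bonds to an aryllithium, 1,4-dimethylpiperazine-2,3-dione and 4-methoxyphenylmagnesium bromide.
4. Forward: 4-(benzyloxy)-3-methoxyphenol → MOM ether → phenol → isopropylcarbamate; one N-silyl mask, put on once, serves two successive directed ortho-metalations (TMS at the future C8a, then the diketone at the future C6) and is lost in the acid work-up of the second; carbamate → triflate; the pyran ring is then built on the finished benzo ring and the MOM group is removed.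
5. Stereochemistry: the target has no stereocentre and its only C=C (C3=C4) lies in a ring, so nothing has to be controlled; the benzoxete CH formed in the key step is transient.

Key step: step 7

Remark: compounds 1, 8, 9 and 16 are taken as purchased. Compound 7 is moisture-sensitive and is carried into step 5 as the crude material. The intermediates 11, 12 and 18 are formed without stereocontrol, which is of no consequence because their stereocentres are destroyed in the same flask.

**Step 1**
Reactants: 1 4-(benzyloxy)-3-methoxyphenol
Product: 2 1-(benzyloxy)-2-methoxy-4-(methoxymethoxy)benzene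
Conditions: MOMCl, i-Pr2NEt, CH2Cl2, 0 °C to rt
Reagents that add atoms: chloromethyl methyl ether (MOMCl), COCCl
Why: The only free phenol should be alkylated by the chloromethyl ether under amine base (Williamson-type O-alkylation to a MOM acetal), the benzyl ether being inert.

**Step 2**
Reactants: 2 1-(benzyloxy)-2-methoxy-4-(methoxymethoxy)benzene
Product: 3 2-methoxy-4-(methoxymethoxy)phenol
Conditions: H2 (1 atm), Pd/C, EtOAc, rt
Reagents that add atoms: none
Why: Heterogeneous hydrogenolysis should cleave the benzylic C–O bond selectively, the MOM acetal and the methyl ether being stable under neutral hydrogenation.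

**Step 3**
Reactants: 3 2-methoxy-4-(methoxymethoxy)phenol
Product: 4 2-methoxy-4-(methoxymethoxy)phenyl propan-2-ylcarbamate
Conditions: i-PrNCO, Et3N (cat.), CH2Cl2, rt
Reagents that add atoms: isopropyl isocyanate, CC(C)N=C=O
Why: Base-catalysed addition of the phenol to the isocyanate (carbamoylation) should give the N-monoalkyl carbamate, which serves as the ortho-directing group and later as a mildly removable precursor of the triflate.

**Step 4**
Reactants: 4 2-methoxy-4-(methoxymethoxy)phenyl propan-2-ylcarbamate
Product: 7 2-methoxy-4-(methoxymethoxy)-6-(trimethylsilyl)phenyl N-(tert-butyldimethylsilyl)-N-(propan-2-yl)carbamate, via N-silyl carbamate 5 (not isolated), via ortho-lithiated carbamate 6 (not isolated)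
Conditions: TBSOTf (1.1 equiv), TMEDA, Et2O, 0 °C to rt; then n-BuLi, TMEDA, −78 °C; then TMSCl, −78 °C to rt; pentane, filtration under Ar, evaporation (no aqueous work-up)
Reagents that add atoms: tert-butyldimethylsilyl triflate (TBSOTf), CC(C)(C)[Si](C)(C)OS(=O)(=O)C(F)(F)F; chlorotrimethylsilane (TMSCl), C[Si](C)(C)Cl
Why: In situ N-silylation masks the acidic N–H, directed ortho-metalation should then take place at the only free position ortho to the carbamate (the strongest directing group, kinetic complex-induced proximity at −78 °C) and not between OMe and OMOM, and C-silylation of 6 gives 7, whose N-silyl group is kept on purpose by the non-hydrolytic work-up so that it also serves the next metalation.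

**Step 5**
Reactants: 7 2-methoxy-4-(methoxymethoxy)-6-(trimethylsilyl)phenyl N-(tert-butyldimethylsilyl)-N-(propan-2-yl)carbamate; 8 1,4-dimethylpiperazine-2,3-dione; 9 4-methoxyphenylmagnesium bromide
Product: 13 2-methoxy-3-[2-(4-methoxyphenyl)-2-oxoacetyl]-4-(methoxymethoxy)-6-(trimethylsilyl)phenyl propan-2-ylcarbamate, via aryllithium 10 (not isolated), via lithium hemiaminalate 11 (not isolated), via bis-hemiaminalate 12 (not isolated)
Conditions: crude 7, s-BuLi, TMEDA, Et2O–THF, −78 °C; cannulation into 8 (suspension), THF, −78 to 0 °C; then 9, 0 °C to rt; 1 M HCl, 0 °C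
Reagents that add atoms: 1,4-dimethylpiperazine-2,3-dione (8), CN1CCN(C)C(=O)C1=O; 4-methoxyphenylmagnesium bromide (9), COc1ccc([Mg]Br)cc1
Why: With the N–H still masked and both positions ortho to the carbamate substituted, directed ortho-metalation should occur at the carbon flanked by OMe and OMOM (cooperative directing groups, the other free CH being shielded by TMS), and sequential addition of aryllithium 10 and then Grignard reagent 9 to the two amide carbonyls of the oxalyl synthon 8, each tetrahedral hemiaminalate surviving until the acid work-up that also hydrolyses the N–Si bond, is the known one-pot synthesis of unsymmetrical 1,2-diketones.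

**Step 6**
Reactants: 13 2-methoxy-3-[2-(4-methoxyphenyl)-2-oxoacetyl]-4-(methoxymethoxy)-6-(trimethylsilyl)phenyl propan-2-ylcarbamate
Product: 15 2-methoxy-3-[2-(4-methoxyphenyl)-2-oxoacetyl]-4-(methoxymethoxy)-6-(trimethylsilyl)phenyl trifluoromethanesulfonate, via ortho-silyl phenol 14 (not isolated)
Conditions: DBU, Et2NH, MeCN, 40 °C; then PhNTf2, rt
Reagents that add atoms: N-phenylbis(trifluoromethanesulfonimide) (PhNTf2), O=S(=O)(N(c1ccccc1)S(=O)(=O)C(F)(F)F)C(F)(F)F
Why: Amidine-induced E1cB fragmentation of the N–H carbamate (the isocyanate being trapped by Et2NH as a urea) should unveil phenoxide 14 under conditions that spare the aryl–Si bond, the MOM acetal and the non-enolisable diketone, and O-sulfonylation with PhNTf2 then gives the ortho-silylaryl triflate.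

**Step 7**
Reactants: 15 2-methoxy-3-[2-(4-methoxyphenyl)-2-oxoacetyl]-4-(methoxymethoxy)-6-(trimethylsilyl)phenyl trifluoromethanesulfonate; 16 3-methylbut-2-enal (prenal)
Product: 20 1-[5-methoxy-7-(methoxymethoxy)-2,2-dimethyl-2H-chromen-6-yl]-2-(4-methoxyphenyl)ethane-1,2-dione, via aryne 17 (not isolated), via benzoxete 18 (not isolated), via ortho-quinone methide 19 (not isolated)
Conditions: CsF (3 equiv), 16 (5 equiv), MeCN, rt to 50 °C
Reagents that add atoms: 3-methylbut-2-enal (16), CC(C)=CC=O
Why: Fluoride attack on silicon with loss of triflate should give aryne 17, whose C8a (the aryne carbon remote from the C5 methoxy group) is attacked by the carbonyl oxygen of prenal, after which the aryl anion at C4a collapses onto the oxocarbenium carbon to give benzoxete 18, which opens by retro-4π electrocyclisation to ortho-quinone methide 19 and recloses between O1 and C2 to the 2H-chromene. The closest known reaction type is the annulation of arynes with α,β-unsaturated aldehydes to 2H-chromenes, itself related to aryne insertion into the C=O bond of formamides. The four-membered ring closes as a formal, asynchronous [2+2] cycloaddition (O–C8a first, then C4–C4a), and the pyran ring closes by thermal disrotatory oxa-6π electrocyclisation of the 1-oxatriene, for which the C5 methoxy group pushes the vinyl arm of 19 to the carbonyl side (Z). No stereocentre is present in the product, the benzoxete CH being transient. The step needs regioselectivity (O to C8a, C to C4a), secured by the inductively withdrawing C5 methoxy group that distorts the aryne and places the developing negative charge on the adjacent C4a, and periselectivity for [2+2] over [4+2] (a 4H-chromene), secured by the hindered β,β-dimethyl terminus and the s-trans preference of prenal. Chemoselectivity for the aldehyde over the two hindered ketone carbonyls should follow from the higher reactivity and the excess of prenal.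

**Step 8**
Reactants: 20 1-[5-methoxy-7-(methoxymethoxy)-2,2-dimethyl-2H-chromen-6-yl]-2-(4-methoxyphenyl)ethane-1,2-dione
Product: 21 1-(7-hydroxy-5-methoxy-2,2-dimethyl-2H-chromen-6-yl)-2-(4-methoxyphenyl)ethane-1,2-dione
Conditions: 3 M aq. HCl (cat.), MeOH, 40 °C
Reagents that add atoms: none
Why: Acid-catalysed acetal exchange with methanol should remove the MOM group (fast for a MOM ether ortho to a carbonyl) and free the C7 phenol that hydrogen-bonds to the C6 carbonyl, the 2,2-dimethyl-2H-chromene and the aryl methyl ethers being stable to dilute acid.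

**Compound list**

1 | 4-(benzyloxy)-3-methoxyphenol | COc1cc(O)ccc1OCc1ccccc1 | starting material
2 | 1-(benzyloxy)-2-methoxy-4-(methoxymethoxy)benzene | COCOc1ccc(OCc2ccccc2)c(OC)c1 | intermediate
3 | 2-methoxy-4-(methoxymethoxy)phenol | COCOc1ccc(O)c(OC)c1 | intermediate
4 | 2-methoxy-4-(methoxymethoxy)phenyl propan-2-ylcarbamate | COCOc1ccc(OC(=O)NC(C)C)c(OC)c1 | intermediate
5 | 2-methoxy-4-(methoxymethoxy)phenyl N-(tert-butyldimethylsilyl)-N-(propan-2-yl)carbamate (not isolated) | COCOc1ccc(OC(=O)N(C(C)C)[Si](C)(C)C(C)(C)C)c(OC)c1 | intermediate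
6 | 6-lithio derivative of 5 (not isolated) | COCOc1cc([Li])c(OC(=O)N(C(C)C)[Si](C)(C)C(C)(C)C)c(OC)c1 | intermediate
7 | 2-methoxy-4-(methoxymethoxy)-6-(trimethylsilyl)phenyl N-(tert-butyldimethylsilyl)-N-(propan-2-yl)carbamate (used crude) | COCOc1cc([Si](C)(C)C)c(OC(=O)N(C(C)C)[Si](C)(C)C(C)(C)C)c(OC)c1 | intermediate
8 | 1,4-dimethylpiperazine-2,3-dione | CN1CCN(C)C(=O)C1=O | starting material
9 | 4-methoxyphenylmagnesium bromide | COc1ccc([Mg]Br)cc1 | starting material
10 | 3-lithio derivative of 7 (lithium between OMe and OMOM; not isolated) | COCOc1cc([Si](C)(C)C)c(OC(=O)N(C(C)C)[Si](C)(C)C(C)(C)C)c(OC)c1[Li] | intermediate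
11 | lithium hemiaminalate from 10 and 8 (racemic; not isolated) | COCOc1cc([Si](C)(C)C)c(OC(=O)N(C(C)C)[Si](C)(C)C(C)(C)C)c(OC)c1C1(O[Li])N(C)CCN(C)C1=O | intermediate
12 | lithium bromomagnesium 2,3-diaryl-1,4-dimethylpiperazine-2,3-diolate from 11 and 9 (diastereomer mixture; not isolated) | COCOc1cc([Si](C)(C)C)c(OC(=O)N(C(C)C)[Si](C)(C)C(C)(C)C)c(OC)c1C1(O[Li])N(C)CCN(C)C1(O[Mg]Br)c1ccc(OC)cc1 | intermediate
13 | 2-methoxy-3-[2-(4-methoxyphenyl)-2-oxoacetyl]-4-(methoxymethoxy)-6-(trimethylsilyl)phenyl propan-2-ylcarbamate | COCOc1cc([Si](C)(C)C)c(OC(=O)NC(C)C)c(OC)c1C(=O)C(=O)c1ccc(OC)cc1 | intermediate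
14 | 1-[3-hydroxy-2-methoxy-6-(methoxymethoxy)-4-(trimethylsilyl)phenyl]-2-(4-methoxyphenyl)ethane-1,2-dione (formed as its amidinium phenoxide; not isolated) | COCOc1cc([Si](C)(C)C)c(O)c(OC)c1C(=O)C(=O)c1ccc(OC)cc1 | intermediate
15 | 2-methoxy-3-[2-(4-methoxyphenyl)-2-oxoacetyl]-4-(methoxymethoxy)-6-(trimethylsilyl)phenyl trifluoromethanesulfonate | COCOc1cc([Si](C)(C)C)c(OS(=O)(=O)C(F)(F)F)c(OC)c1C(=O)C(=O)c1ccc(OC)cc1 | intermediate
16 | 3-methylbut-2-enal (prenal) | CC(C)=CC=O | starting material
17 | aryne: 1-[2-methoxy-6-(methoxymethoxy)-3,4-didehydrophenyl]-2-(4-methoxyphenyl)ethane-1,2-dione (not isolated) | COCOC1=CC#CC(OC)=C1C(=O)C(=O)c1ccc(OC)cc1 | intermediate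
18 | benzoxete: 2-(2-methylprop-1-enyl)-2H-benzoxete carrying OMe, the diketone and OMOM (racemic; not isolated) | COCOc1cc2OC(C=C(C)C)c2c(OC)c1C(=O)C(=O)c1ccc(OC)cc1 | intermediate
19 | ortho-quinone methide: (Z)-6-(3-methylbut-2-enylidene)cyclohexa-2,4-dien-1-one carrying OMe, the diketone and OMOM (not isolated) | O=C1C=C(OCOC)C(C(=O)C(=O)c2ccc(OC)cc2)=C(OC)/C1=C/C=C(C)C | intermediate
20 | 1-[5-methoxy-7-(methoxymethoxy)-2,2-dimethyl-2H-chromen-6-yl]-2-(4-methoxyphenyl)ethane-1,2-dione | COCOc1cc2OC(C)(C)C=Cc2c(OC)c1C(=O)C(=O)c1ccc(OC)cc1 | intermediate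
21 | 1-(7-hydroxy-5-methoxy-2,2-dimethyl-2H-chromen-6-yl)-2-(4-methoxyphenyl)ethane-1,2-dione | COc1ccc(C(=O)C(=O)c2c(O)cc3c(c2OC)C=CC(C)(C)O3)cc1 | target

**Step count and risks**

Total step count: 8. Longest linear sequence: 8 steps (1 → 21); compounds 8, 9 and 16 enter as purchased reagents.

Steps most likely to fail, in order of risk:

Step 5. What may go wrong: the hindered, doubly ortho-oxygenated aryllithium may add sluggishly to the dione synthon or be protonated. Control over the two successive additions may also be lost (symmetrical diketones, or over-addition after premature collapse of the first hemiaminalate). Partial loss of the N-silyl group while 7 is handled would lead to deprotonation at nitrogen and fragmentation of the carbamate. Fallback, setting out from 7 and returning at 13: the same lithiation of 7 is quenched with I2, and NaHSO4 work-up, which removes the N-silyl group, should give 3-iodo-2-methoxy-4-(methoxymethoxy)-6-(trimethylsilyl)phenyl propan-2-ylcarbamate F1. Sonogashira coupling of F1 with 1-ethynyl-4-methoxybenzene (PdCl2(PPh3)2, CuI, Et3N, DMF, 60 °C) should give the diarylalkyne 2-methoxy-4-(methoxymethoxy)-3-[(4-methoxyphenyl)ethynyl]-6-(trimethylsilyl)phenyl propan-2-ylcarbamate F2. Oxidation of the alkyne to the 1,2-diketone (PdCl2 cat., DMSO, 100 °C) should then give 13. The diketone is thus built by cross-coupling and alkyne oxidation instead of by double carbonyl addition.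

Step 7. What may go wrong: the aryne may be consumed by pathways other than capture at the enal carbonyl. These are fluoride-promoted self-condensation of prenal, proton transfer within the zwitterion instead of C–C closure, addition across a ketone carbonyl of a second molecule, and oligomerisation. Fallback, setting out from 15 and returning at 20: the aryne is generated with CsF in DMF, which acts as solvent and as a far more abundant carbonyl partner. Insertion into the formamide C=O bond with the same regiochemistry, followed by aqueous work-up, should give the salicylaldehyde 6-hydroxy-2-methoxy-3-[2-(4-methoxyphenyl)-2-oxoacetyl]-4-(methoxymethoxy)benzaldehyde F3. A Petasis reaction of F3 with (2-methylprop-1-en-1-yl)boronic acid and Bn2NH (dioxane, 90 °C) should give the allylic amine 1-{3-[1-(dibenzylamino)-3-methylbut-2-en-1-yl]-4-hydroxy-2-methoxy-6-(methoxymethoxy)phenyl}-2-(4-methoxyphenyl)ethane-1,2-dione F4. On heating, F4 should lose the amine to give ortho-quinone methide 19, which closes to 20.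

Step 6. What may go wrong: the 1,2-diketone may be degraded by the amine and amidine, and O-sulfonylation of the doubly ortho-substituted phenoxide may be slow enough for protodesilylation or carbon-to-oxygen silyl migration to compete. Fallback, setting out from 7 and returning at 20, in which the diketone is introduced only after the annulation: lithiation of 7 as in step 5, quench with BrCF2CF2Br and NaHSO4 work-up should give 3-bromo-2-methoxy-4-(methoxymethoxy)-6-(trimethylsilyl)phenyl propan-2-ylcarbamate F5. Treatment with DBU and Et2NH and then PhNTf2 should give 3-bromo-2-methoxy-4-(methoxymethoxy)-6-(trimethylsilyl)phenyl trifluoromethanesulfonate F6. CsF and prenal in MeCN should give 6-bromo-5-methoxy-7-(methoxymethoxy)-2,2-dimethyl-2H-chromene F7. Bromine–lithium exchange on F7 (n-BuLi, THF, −78 °C), addition to 8, then 9, and cold dilute acid work-up should give 20.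

**Further compounds**

F1 | step 5 | 3-iodo-2-methoxy-4-(methoxymethoxy)-6-(trimethylsilyl)phenyl propan-2-ylcarbamate | COCOc1cc([Si](C)(C)C)c(OC(=O)NC(C)C)c(OC)c1I
F2 | step 5 | 2-methoxy-4-(methoxymethoxy)-3-[(4-methoxyphenyl)ethynyl]-6-(trimethylsilyl)phenyl propan-2-ylcarbamate | COCOc1cc([Si](C)(C)C)c(OC(=O)NC(C)C)c(OC)c1C#Cc1ccc(OC)cc1
F3 | step 7 | 6-hydroxy-2-methoxy-3-[2-(4-methoxyphenyl)-2-oxoacetyl]-4-(methoxymethoxy)benzaldehyde | COCOc1cc(O)c(C=O)c(OC)c1C(=O)C(=O)c1ccc(OC)cc1
F4 | step 7 | 1-{3-[1-(dibenzylamino)-3-methylbut-2-en-1-yl]-4-hydroxy-2-methoxy-6-(methoxymethoxy)phenyl}-2-(4-methoxyphenyl)ethane-1,2-dione (racemic) | COCOc1cc(O)c(C(C=C(C)C)N(Cc2ccccc2)Cc2ccccc2)c(OC)c1C(=O)C(=O)c1ccc(OC)cc1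
F5 | step 6 | 3-bromo-2-methoxy-4-(methoxymethoxy)-6-(trimethylsilyl)phenyl propan-2-ylcarbamate | COCOc1cc([Si](C)(C)C)c(OC(=O)NC(C)C)c(OC)c1Br
F6 | step 6 | 3-bromo-2-methoxy-4-(methoxymethoxy)-6-(trimethylsilyl)phenyl trifluoromethanesulfonate | COCOc1cc([Si](C)(C)C)c(OS(=O)(=O)C(F)(F)F)c(OC)c1Br
F7 | step 6 | 6-bromo-5-methoxy-7-(methoxymethoxy)-2,2-dimethyl-2H-chromene | COCOc1cc2OC(C)(C)C=Cc2c(OC)c1Br
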